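**Strategy.** The plan rests on cutting ring A at C8–C8a and C4a–C5. This leaves ring C as an enantiopure 5-bromo-2-aryl-2,3-dihydropyran-4-one, with C2 and ring B in place, and a 1-methoxy-3-silyloxy diene whose nucleophilic terminus carries the prenyl group. The key step exploits the 1,3-placement of oxygen on C7 and C8a around prenyl-bearing C8, and the fact that the C4a–C8a fusion bond is the enone C=C of ring C. In one operation it forms both bonds, closes ring A and aromatises it by loss of methanol, HBr and silicon, so that the 7-hydroxy-8-prenyl pattern needs no phenol prenylation. C2 stems from a catalytic asymmetric hetero-Diels–Alder reaction.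

Key step: step 7

Assumption: the sense of induction of the (S,S)-configured chromium catalyst is taken by analogy with simple aromatic aldehydes (diene on the Si face, hence 2S). It is to be verified on the bromopyranone by anomalous-dispersion X-ray analysis, and the antipodal catalyst is equally accessible.

Remarks on the design:
- **Order of eliminations.** In the cis-fused adduct of the key step, Br on C4a and H on C8a lie on the same face, and C8a–H is not acidified by any carbonyl group. An anti-E2 loss of HBr across C4a–C8a is therefore not available. The aromatisation is ordered as methanol first and HBr second, with the C7 oxygen re-silylated in between.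
- **Protecting group.** The 2′-oxygen is carried as a tert-butyldimethylsilyl ether, not as an acetal-type group. An aryl acetal would be ionised by a silyl triflate or a zinc halide in the presence of an enol silane. Its acidic removal would also endanger the ortho-prenylphenol and the benzylic C2–O1 bond, which two ring-B oxygens activate.
- **Bromination.** Electrophilic bromine is never offered to the finished pyranone, whose vinylogous ester is less nucleophilic than the chromene alkene and ring B. It is delivered instead to the enol silane of the primary hetero-Diels–Alder adduct.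

Step 1
Reactants: 1 resorcinol; 2 3-methylbut-2-enal
Product: 3 2,2-dimethyl-2H-chromen-7-ol
Conditions: pyridine, 115 °C (1 in excess)
Reagents that add atoms: none
Why: Base-mediated chromenylation (aldol-type C-alkylation of the phenoxide, dehydration to an ortho-quinone methide, oxa-6π electrocyclisation) is the standard formal [3+3] route to 2,2-dimethylchromenes, and resorcinol should react at C4, para to the second hydroxyl, rather than at the crowded C2, so that the 7-hydroxy isomer is expected to dominate while excess resorcinol suppresses double annulation.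

Step 2
Reactants: 3 2,2-dimethyl-2H-chromen-7-ol
Product: 4 7-hydroxy-2,2-dimethyl-2H-chromene-6-carbaldehyde
Conditions: MgCl2, Et3N, (CH2O)n, MeCN, reflux; then 1 M HCl
Reagents that add atoms: paraformaldehyde (as formaldehyde), C=O
Why: Casnati–Skattebøl ortho-formylation, in which the magnesium phenoxide delivers formaldehyde only to an ortho carbon and a second formaldehyde oxidises the benzylic alkoxide by hydride transfer; of the two ortho sites the open C6 should be taken rather than C8, which is wedged between two oxygens, as is usual for 3-alkoxyphenols.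

Step 3
Reactants: 4 7-hydroxy-2,2-dimethyl-2H-chromene-6-carbaldehyde
Product: 5 7-(tert-butyldimethylsilyloxy)-2,2-dimethyl-2H-chromene-6-carbaldehyde
Conditions: TBSCl, imidazole, DMF, rt
Reagents that add atoms: tert-butyldimethylsilyl chloride, CC(C)(C)[Si](C)(C)Cl
Why: Routine imidazole-promoted O-silylation, giving a group that is inert to silyl triflate in the presence of enol silanes (step 7) and can later be removed by fluoride without strong acid or base.

Step 4
Reactants: 5 7-(tert-butyldimethylsilyloxy)-2,2-dimethyl-2H-chromene-6-carbaldehyde; 6 (E)-1-methoxy-3-(trimethylsilyloxy)buta-1,3-diene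
Product: 9 (2S)-5-bromo-2-[7-(tert-butyldimethylsilyloxy)-2,2-dimethyl-2H-chromen-6-yl]-2,3-dihydro-4H-pyran-4-one, via silyl enol ether cycloadduct 7 (not isolated), via bromo acetal ketone 8 (not isolated)
Conditions: (S,S)-(salen)CrBF4 (5 mol %; salen = N,N'-bis(3,5-di-tert-butylsalicylidene)cyclohexane-1,2-diamine dianion), 4 Å MS, t-BuOMe, −20 °C, 6 (1.0 equiv); then NBS (1.0 equiv), THF, −78 °C; then Et3N, −78 °C → rt; recrystallisation
Reagents that add atoms: N-bromosuccinimide, O=C1CCC(=O)N1Br
Why: Lewis acid-catalysed enantioselective hetero-Diels–Alder reaction, in which the chiral (salen)chromium cation binds the aldehyde and admits the diene only to its Si face in a concerted endo [4+2] that sets C2 as S and leaves the enol silane of 7 intact; this enol silane, the most nucleophilic π-bond present, should take up Br+ from one equivalent of NBS at −78 °C faster than the chromene alkene or ring B, and Et3N then expels methanol from 8 by E1cB elimination without touching the C2–O bond.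

Step 5
Reactants: 10 (E)-4-methoxybut-3-en-2-one; 11 1-bromo-3-methylbut-2-ene
Product: 12 (E)-1-methoxy-7-methylocta-1,6-dien-3-one
Conditions: LiN(i-Pr)2, THF, −78 °C; then 11, DMPU, −78 → −30 °C
Reagents that add atoms: none
Why: Stork–Danheiser-type alkylation, in which the amide base removes a proton from the methyl group (the only α′-position of the vinylogous ester) and the lithium enolate is captured by the reactive primary allylic bromide in an SN2 reaction.

Step 6
Reactants: 12 (E)-1-methoxy-7-methylocta-1,6-dien-3-one
Product: 13 (1E,3Z)-1-methoxy-7-methyl-3-(trimethylsilyloxy)octa-1,3,6-triene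
Conditions: TMSOTf, Et3N, Et2O, 0 °C; pentane extraction, used without chromatography
Reagents that add atoms: trimethylsilyl trifluoromethanesulfonate, C[Si](C)(C)OS(=O)(=O)C(F)(F)F
Why: Soft enolisation with a silyl triflate and a tertiary amine is the standard preparation of 4-substituted 1-methoxy-3-silyloxy dienes and should give the (3Z)-enol silane, in which the prenyl-bearing chain points away from the methoxyvinyl group and so occupies the outside position of the s-cis diene.

Step 7
Reactants: 9 (2S)-5-bromo-2-[7-(tert-butyldimethylsilyloxy)-2,2-dimethyl-2H-chromen-6-yl]-2,3-dihydro-4H-pyran-4-one; 13 (1E,3Z)-1-methoxy-7-methyl-3-(trimethylsilyloxy)octa-1,3,6-triene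
Product: 17 (2S)-2-[7-(tert-butyldimethylsilyloxy)-2,2-dimethyl-2H-chromen-6-yl]-7-hydroxy-8-(3-methylbut-2-en-1-yl)-2,3-dihydro-4H-chromen-4-one, via bromo cycloadduct 14 (not isolated), via bromo enedione 15 (not isolated), via aryl trimethylsilyl ether 16 (not isolated)
Conditions: 13 (1.5 equiv), TMSOTf (0.2 equiv), 2,6-di-tert-butylpyridine (0.3 equiv), CH2Cl2, −78 → −40 °C; then Et3N (5 equiv), TMSOTf (1.5 equiv), −78 → 0 °C; then aq. citric acid, THF, 0 °C
Reagents that add atoms: none
Why: Proposed new method: O-silylation of the C4 carbonyl turns 9 into a 4-silyloxypyranylium ion that is electrophilic only at C8a, the prenyl-bearing enol-silane terminus of 13 bonds there (Mukaiyama–Michael addition, a known reaction of 2,3-dihydropyran-4-ones), and the α-bromo enol silane so formed attacks the methoxy-oxocarbenium carbon C5 through C4a, closing ring A in a favoured 6-(enolexo)-exo-trig mode that is the stepwise counterpart of a [4+2] cycloaddition and gives 14. The closest known reaction types are Diels–Alder/aromatisation sequences of 1-alkoxy-3-silyloxy dienes with 2-halo enones, haloquinones and 3-acceptor-substituted chromones, but a β-oxygenated 2-bromo enone has not been used in this role. Since Br on C4a and H on C8a are cis in 14 and any ionic loss of HBr at that stage would be drawn to the more activated C5–H (which would strand the methoxy group on ring A and later force O1 out), methanol goes first: the silyl triflate ionises the allylic C5–OMe bond, MeOSiMe3 departs and 15 results with C5 sp2. Soft enolisation with TMSOTf/Et3N then turns the C7 ketone into its cross-conjugated silyl dienol ether, a bromocyclohexadiene whose tertiary allylic bromide has H-8a as its only β-hydrogen, so that HBr leaves with irreversible aromatisation to 16, and aqueous citric acid frees the C7 phenol. Two selectivities are needed: regiochemistry, which follows from the polarity match of nucleophilic C8 with electrophilic C8a and thereby places prenyl on C8 and oxygen on C7, and retention of O1, which is secured because no free C7 enolate is formed (base-free cold first stage, enol trapped on silicon in the second, excess amine buffering the triflate) while bromide is much the better nucleofuge. No lasting stereocentre is created, since C4a, C5, C8 and C8a all end up sp2, and C2 is a spectator whose C2–O1 bond and neighbouring C3–H bonds see only catalytic silyl triflate at low temperature and a tertiary amine at or below 0 °C.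

Step 8
Reactants: 17 (2S)-2-[7-(tert-butyldimethylsilyloxy)-2,2-dimethyl-2H-chromen-6-yl]-7-hydroxy-8-(3-methylbut-2-en-1-yl)-2,3-dihydro-4H-chromen-4-one
Product: 18 (2S)-7-hydroxy-2-(7-hydroxy-2,2-dimethyl-2H-chromen-6-yl)-8-(3-methylbut-2-en-1-yl)-2,3-dihydro-4H-chromen-4-one
Conditions: KHF2, MeOH, rt
Reagents that add atoms: none
Why: Fluoride-induced cleavage of a phenolic silyl ether (Si–F bond formation) with weakly acidic KHF2 avoids both the basic medium that would open ring C to the chalcone and racemise C2 and the strong acid that would cyclise the ortho-prenylphenol.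

**Compound list**

1 | resorcinol | Oc1cccc(O)c1 | starting material
2 | 3-methylbut-2-enal | CC(C)=CC=O | starting material
3 | 2,2-dimethyl-2H-chromen-7-ol | CC1(C)C=Cc2ccc(O)cc2O1 | intermediate
4 | 7-hydroxy-2,2-dimethyl-2H-chromene-6-carbaldehyde | CC1(C)C=Cc2cc(C=O)c(O)cc2O1 | intermediate
5 | 7-(tert-butyldimethylsilyloxy)-2,2-dimethyl-2H-chromene-6-carbaldehyde | CC1(C)C=Cc2cc(C=O)c(O[Si](C)(C)C(C)(C)C)cc2O1 | intermediate
6 | (E)-1-methoxy-3-(trimethylsilyloxy)buta-1,3-diene | CO/C=C/C(=C)O[Si](C)(C)C | starting material
7 | (2R,6S)-6-[7-(tert-butyldimethylsilyloxy)-2,2-dimethyl-2H-chromen-6-yl]-2-methoxy-4-(trimethylsilyloxy)-5,6-dihydro-2H-pyran (2,6-cis, endo adduct) | CO[C@H]1C=C(O[Si](C)(C)C)C[C@@H](c2cc3c(cc2O[Si](C)(C)C(C)(C)C)OC(C)(C)C=C3)O1 | intermediate (not isolated)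
8 | (6S)-3-bromo-6-[7-(tert-butyldimethylsilyloxy)-2,2-dimethyl-2H-chromen-6-yl]-2-methoxyoxan-4-one (epimers at C2 and C3, of no consequence) | COC1O[C@H](c2cc3c(cc2O[Si](C)(C)C(C)(C)C)OC(C)(C)C=C3)CC(=O)C1Br | intermediate (not isolated)
9 | (2S)-5-bromo-2-[7-(tert-butyldimethylsilyloxy)-2,2-dimethyl-2H-chromen-6-yl]-2,3-dihydro-4H-pyran-4-one | O=C1C[C@@H](c2cc3c(cc2O[Si](C)(C)C(C)(C)C)OC(C)(C)C=C3)OC=C1Br | intermediate
10 | (E)-4-methoxybut-3-en-2-one | CO/C=C/C(C)=O | starting material
11 | 1-bromo-3-methylbut-2-ene | CC(C)=CCBr | starting material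
12 | (E)-1-methoxy-7-methylocta-1,6-dien-3-one | CO/C=C/C(=O)CCC=C(C)C | intermediate
13 | (1E,3Z)-1-methoxy-7-methyl-3-(trimethylsilyloxy)octa-1,3,6-triene | CO/C=C/C(O[Si](C)(C)C)=C/CC=C(C)C | intermediate
14 | (2S)-4a-bromo-2-[7-(tert-butyldimethylsilyloxy)-2,2-dimethyl-2H-chromen-6-yl]-5-methoxy-8-(3-methylbut-2-en-1-yl)-7-(trimethylsilyloxy)-2,3,4a,5,8,8a-hexahydro-4H-chromen-4-one (cis-fused; transient centres C4a, C5, C8, C8a not defined) | O=C1C[C@@H](c2cc3c(cc2O[Si](C)(C)C(C)(C)C)OC(C)(C)C=C3)OC2C(CC=C(C)C)C(O[Si](C)(C)C)=CC(OC)C12Br | intermediate (not isolated)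
15 | (2S)-4a-bromo-2-[7-(tert-butyldimethylsilyloxy)-2,2-dimethyl-2H-chromen-6-yl]-8-(3-methylbut-2-en-1-yl)-2,3,8,8a-tetrahydro-4H-chromene-4,7(4aH)-dione (transient centres not defined) | O=C1C[C@@H](c2cc3c(cc2O[Si](C)(C)C(C)(C)C)OC(C)(C)C=C3)OC2C(CC=C(C)C)C(=O)C=CC12Br | intermediate (not isolated)
16 | (2S)-2-[7-(tert-butyldimethylsilyloxy)-2,2-dimethyl-2H-chromen-6-yl]-8-(3-methylbut-2-en-1-yl)-7-(trimethylsilyloxy)-2,3-dihydro-4H-chromen-4-one | CC(C)=CCc1c(O[Si](C)(C)C)ccc2c1O[C@H](c1cc3c(cc1O[Si](C)(C)C(C)(C)C)OC(C)(C)C=C3)CC2=O | intermediate (not isolated)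
17 | (2S)-2-[7-(tert-butyldimethylsilyloxy)-2,2-dimethyl-2H-chromen-6-yl]-7-hydroxy-8-(3-methylbut-2-en-1-yl)-2,3-dihydro-4H-chromen-4-one | CC(C)=CCc1c(O)ccc2c1O[C@H](c1cc3c(cc1O[Si](C)(C)C(C)(C)C)OC(C)(C)C=C3)CC2=O | intermediate
18 | (2S)-7-hydroxy-2-(7-hydroxy-2,2-dimethyl-2H-chromen-6-yl)-8-(3-methylbut-2-en-1-yl)-2,3-dihydro-4H-chromen-4-one | CC(C)=CCc1c(O)ccc2c1O[C@H](c1cc3c(cc1O)OC(C)(C)C=C3)CC2=O | target

**Total step count:** 8. **Longest linear sequence:** 6 steps (1, 2, 3, 4, 7, 8).

**Steps most likely to fail**

1. **Step 7.**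
- What may go wrong:
  - The cascade may stall after the first C–C bond, leaving an open-chain Michael adduct that does not close.
  - The prenyl alkene may intercept the oxocarbenium ion.
  - O1 may be expelled from C8a once the C7 oxygen can push.
  - Enantiopurity may erode through reversible ionisation of the C2–O1 bond.
- Fallback (known chemistry, from 4 and 11, rejoining at 18): 4 is converted with MOMCl/i-Pr2NEt into 7-(methoxymethoxy)-2,2-dimethyl-2H-chromene-6-carbaldehyde F1. In parallel, commercial 2,4-dihydroxyacetophenone F2 is C-prenylated with 11 (KOH, H2O) to 1-[2,4-dihydroxy-3-(3-methylbut-2-en-1-yl)phenyl]ethanone F3. This is protected at the non-chelated 4-hydroxyl (MOMCl, K2CO3, acetone) as 1-[2-hydroxy-4-(methoxymethoxy)-3-(3-methylbut-2-en-1-yl)phenyl]ethanone F4. Claisen–Schmidt condensation of F1 and F4 (KOH, EtOH) gives the bis-MOM 2′-hydroxychalcone F5. NaOAc in refluxing EtOH closes it by oxa-Michael addition to the racemic bis-MOM flavanone F6. Preparative HPLC on a chiral stationary phase delivers the (2S)-bis-MOM flavanone F7, and the other antipode is recycled through F5 with base. Dilute HCl in MeOH at rt removes both acetals to give 18.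

2. **Step 4.**
- What may go wrong: the hindered, electron-rich aldehyde may react sluggishly or with poor facial selectivity. Bromination may also spill over from the enol silane to the chromene alkene if the stoichiometry is not exact.
- Fallback (from 5 and 10, rejoining at 9): the halogen is brought in with the diene, and the stereocentre is set in an aldol manifold instead of a concerted cycloaddition. Addition of Br2 to 10 (CH2Cl2, −78 °C) gives 3,4-dibromo-4-methoxybutan-2-one F8. Et3N dehydrobrominates it to (Z)-3-bromo-4-methoxybut-3-en-2-one F9. TMSOTf/Et3N then gives (1Z)-2-bromo-1-methoxy-3-(trimethylsilyloxy)buta-1,3-diene F10. A Ti(OiPr)4/(S)-BINOL-catalysed Mukaiyama aldol addition of F10 to 5 (4 Å MS, Et2O) furnishes, after desilylation, (1Z,5S)-2-bromo-5-[7-(tert-butyldimethylsilyloxy)-2,2-dimethyl-2H-chromen-6-yl]-5-hydroxy-1-methoxypent-1-en-3-one F11. Brief treatment with catalytic TFA (CH2Cl2, 0 °C) cyclises F11 to 9 by addition–elimination.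

3. **Step 5.**
- What may go wrong: proton transfer between enolate and product, double alkylation, and self-condensation of the enolate on warming may erode the monoalkylation.
- Fallback (from 11, rejoining at 12): the carbon chain is built first and the methoxyvinyl ketone is made last. The lithium enolate of ethyl acetate (LiN(i-Pr)2, THF/DMPU, −78 °C) is alkylated with 11 to ethyl 5-methylhex-4-enoate F12. MeNHOMe·HCl/i-PrMgCl converts it into N-methoxy-N,5-dimethylhex-4-enamide F13. Ethynylmagnesium bromide gives 7-methyloct-6-en-1-yn-3-one F14. DABCO-catalysed conjugate addition of methanol to F14 gives 12.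

**Further compounds**

F1 | step 7 | 7-(methoxymethoxy)-2,2-dimethyl-2H-chromene-6-carbaldehyde | COCOc1cc2c(cc1C=O)C=CC(C)(C)O2
F2 | step 7 | 2,4-dihydroxyacetophenone | CC(=O)c1ccc(O)cc1O
F3 | step 7 | 1-[2,4-dihydroxy-3-(3-methylbut-2-en-1-yl)phenyl]ethanone | CC(=O)c1ccc(O)c(CC=C(C)C)c1O
F4 | step 7 | 1-[2-hydroxy-4-(methoxymethoxy)-3-(3-methylbut-2-en-1-yl)phenyl]ethanone | CC(=O)c1ccc(OCOC)c(CC=C(C)C)c1O
F5 | step 7 | (E)-1-[2-hydroxy-4-(methoxymethoxy)-3-(3-methylbut-2-en-1-yl)phenyl]-3-[7-(methoxymethoxy)-2,2-dimethyl-2H-chromen-6-yl]prop-2-en-1-one | COCOc1ccc(C(=O)/C=C/c2cc3c(cc2OCOC)OC(C)(C)C=C3)c(O)c1CC=C(C)C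
F6 | step 7 | rac-7-(methoxymethoxy)-2-[7-(methoxymethoxy)-2,2-dimethyl-2H-chromen-6-yl]-8-(3-methylbut-2-en-1-yl)-2,3-dihydro-4H-chromen-4-one | COCOc1ccc2c(c1CC=C(C)C)OC(c1cc3c(cc1OCOC)OC(C)(C)C=C3)CC2=O
F7 | step 7 | (2S)-7-(methoxymethoxy)-2-[7-(methoxymethoxy)-2,2-dimethyl-2H-chromen-6-yl]-8-(3-methylbut-2-en-1-yl)-2,3-dihydro-4H-chromen-4-one | COCOc1ccc2c(c1CC=C(C)C)O[C@H](c1cc3c(cc1OCOC)OC(C)(C)C=C3)CC2=O
F8 | step 4 | 3,4-dibromo-4-methoxybutan-2-one | COC(Br)C(Br)C(C)=O
F9 | step 4 | (Z)-3-bromo-4-methoxybut-3-en-2-one | CO/C=C(Br)/C(C)=O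
F10 | step 4 | (1Z)-2-bromo-1-methoxy-3-(trimethylsilyloxy)buta-1,3-diene | CO/C=C(Br)/C(=C)O[Si](C)(C)C
F11 | step 4 | (1Z,5S)-2-bromo-5-[7-(tert-butyldimethylsilyloxy)-2,2-dimethyl-2H-chromen-6-yl]-5-hydroxy-1-methoxypent-1-en-3-one | CO/C=C(Br)/C(=O)C[C@@H](c1cc2c(cc1O[Si](C)(C)C(C)(C)C)OC(C)(C)C=C2)O
F12 | step 5 | ethyl 5-methylhex-4-enoate | CCOC(=O)CCC=C(C)C
F13 | step 5 | N-methoxy-N,5-dimethylhex-4-enamide | CON(C)C(=O)CCC=C(C)C
F14 | step 5 | 7-methyloct-6-en-1-yn-3-one | C#CC(=O)CCC=C(C)C
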